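## Analysis of the target

Target 20 is a 2,3-dihydro-1-benzofuran in which benzene ring A is fused to dihydrofuran ring B (O1, C2, C3, C3a, C7a). C2 carries a 3-oxoprop-1-en-2-yl group, C3 a 3-methylbutanoyloxy group, and C5, para to O1, a 1-acetoxyethyl group. There are three stereocentres: C2 (R) and C3 (R) are neighbours and hold their substituents cis on ring B, whereas C1' (S) of the side chain is too far from the ring to be steered by it. The sensitive groups are the 2-substituted propenal (a Michael acceptor that polymerises easily), the C3 ester, which can leave together with H2 to give the aromatic benzofuran, and the C1' acetate, a p-alkoxybenzylic ester that ionises under acid. The difficulties are the cis C2/C3 pair in one absolute sense, two different esters on two secondary benzylic oxygens, and the need to bring in the aldehyde late. The strategy rests on the C2–C3 bond of ring B: it joins a benzylic carbinol carbon (C3) to an oxygen-bearing allylic carbon (C2) that carries a 2-propenyl branch, the pattern left when a γ-alkoxyallyl metal reagent adds to an aryl aldehyde. The other ring bond to be made, O1–C7a, is an aryl–oxygen bond that an ortho halogen on that aldehyde can supply.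

## Retrosynthetic reasoning

**Aldehyde C–H/C–O adjustment (20 ⇒ 19 ⇒ 18).** The enal is the most fragile group and is removed first. It is traced to the primary allylic alcohol 19 and then to the 2-propenyl compound 18 by allylic C–H oxidation of the methyl group. The forward steps must oxidise the methyl group and not the C2–H, and must leave two benzylic esters intact.

**The two esters (18 ⇒ 17 ⇒ 16 ⇒ 14 + 15).** The acetate is cut to alcohol 17 and this to methyl ketone 16, so that C1' is set by a catalyst-controlled carbonyl reduction independent of ring B. The isovalerate is cut to alcohol 14 and acid 15. Keeping C1' as a ketone until the C3 hydroxyl has been acylated means each ester is introduced when its oxygen is the only free hydroxyl, so the two secondary benzylic oxygens never compete.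

**O1–C7a (14 ⇒ 13).** Ring B is opened at the aryl–oxygen bond, giving bromo diol 13. Cutting O1–C2 instead would call for a displacement at C2 with inversion, which would turn a syn precursor into the trans ring. Forming the bond at the aromatic carbon leaves both stereocentres untouched, so syn maps onto cis. Only the C2 hydroxyl can close a five-membered ring, so the diol needs no differentiation.

**Acetal removal (13 ⇒ 12).** The ketone and the C2 hydroxyl are masked as a dioxolane and a methoxymethyl ether in 12. Both are acetals and fall in one acidic operation.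

**C2–C3, the strategic bond (12 ⇒ 4 + 10).** The bond between the carbinol carbon and the alkoxy-bearing carbon is cut, giving aldehyde 4 and (Z)-γ-alkoxy-β-methylallyl boronate 10. This one union delivers every carbon of ring B and the 2-propenyl branch, sets both ring stereocentres, and leaves the bromine where the aryl–oxygen bond is needed. The forward reaction must be syn-selective (from the (Z) geometry of 10), face-selective (from a chiral acid catalyst) and selective for the aldehyde (the second carbonyl is a ketal).

**Aldehyde 4 (4 ⇒ 3 ⇒ 2 ⇒ 1).** The formyl group is traced to a benzylic bromide 3 and to the methyl group of ketal 2, which comes from ketone 1. The arene already has the acetyl carbon, the bromine and the future C3 carbon in the right 1,2,4-relationship, so no aromatic substitution chemistry is needed.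

**Boronate 10 (10 ⇒ 6 + 7; 6 ⇒ 5).** The C–B bond is cut to the chelated (Z)-oxyallyl anion of ether 6 and borate 7. Ether 6 comes from alcohol 5. The (Z) geometry is fixed when the anion is formed.

## Alternatives that were turned down

**Alternative 1:** Here ring A itself is disconnected, at C3a–C7a and C4–C5. A 3-alkoxy-2-pyrone ester of sugar-acid origin, methyl 3-{[(3R,4R)-4-(tert-butyldimethylsilyloxy)-2-methylhex-1-en-5-yn-3-yl]oxy}-2-oxo-2H-pyran-6-carboxylate A2, would undergo an intramolecular Diels–Alder reaction of the pyrone diene with the tethered alkyne. The bridged lactone would then aromatise by cycloreversion to methyl (2R,3R)-3-(tert-butyldimethylsilyloxy)-2-(prop-1-en-2-yl)-2,3-dihydro-1-benzofuran-5-carboxylate A1.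
- In its favour: rings A and B appear together without any metal, the O1–aryl bond exists from the start, and the tether fixes the position of the ester. On the aryl–oxygen bond it is stronger than the chosen route, which needs a halide and a copper step.
- Against it: both ring stereocentres must already be present in A2, so the stereochemical problem is only moved into an acyclic alkyne diol that needs its own asymmetric C–C bond formation. The pyrone oxygen must be alkylated at a hindered secondary allylic carbon. A2 is also an allyl vinyl ether (pyrone C3=C4 and the 2-propenyl group), so a Claisen shift competes at the temperature of the cycloaddition.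
- After the key step, the C5 ester still has to become the (S)-1-acetoxyethyl group and the silyl ether the isovalerate, before the allylic oxidation. The sequence is clearly longer than the chosen one, which buys the arene with the acetyl carbon in place and sets the stereocentres in the bond-forming step.

**Alternative 2:** Here the C3–H and C1'–H bonds are disconnected. Racemic 5-acetyl-2-(2,2-dimethyl-1,3-dioxan-5-yl)-1-benzofuran-3(2H)-one A4 would be reduced by asymmetric transfer hydrogenation while C2 epimerises through its aromatic enol, giving (2R,3R)-2-(2,2-dimethyl-1,3-dioxan-5-yl)-5-[(1S)-1-hydroxyethyl]-2,3-dihydro-1-benzofuran-3-ol A3.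
- In its favour: three stereocentres from one catalyst and a racemic, easily made substrate. On stereochemical economy it is stronger than the chosen route, which uses two separate asymmetric steps.
- Against it: A3 has two free secondary benzylic hydroxyls that must receive different acyl groups, and nothing in the structure tells them apart. The sense at C3 is tied to the sense at C1' by the single catalyst and cannot be corrected independently. The C2 substituent is a masked 1,3-diol that still needs deprotection, a selective mono-elimination and an oxidation to become the propenal, all in the presence of the other oxygens.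
- The chosen route gives up the single stereo-defining step for independent control of ring and side chain and for an acylation order in which each ester goes on when its oxygen is the only free hydroxyl.

**Alternative 3:** Here O1–C2 is formed while the O1–CMe2 bond of a chroman is broken. The cis-diol monoester (3R,4R)-6-[(1S)-1-acetoxyethyl]-3-hydroxy-2,2-dimethyl-3,4-dihydro-2H-chromen-4-yl 3-methylbutanoate A6 would be triflated. O1 would displace the triflate with inversion, the old O1–C bond would open to a tertiary cation, and loss of a methyl proton would give (2R,3R)-5-[(1S)-1-acetoxyethyl]-2-(prop-1-en-2-yl)-2,3-dihydro-1-benzofuran-3-yl 3-methylbutanoate A5, which is identical with 18.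
- In its favour: it is short and stereospecific (cis diol to cis ring), and both esters are in place before the key step. On step count it is stronger than the chosen route.
- Against it: the key step is a cationic rearrangement that no element of A6 steers. The axial triflate has an anti-periplanar C4–H, so elimination to the chromene enol ester competes. The tertiary cation can also lose the ring proton to give the 2-isopropylidene enol ether, which is conjugated with O1. The conditions are those under which the p-alkoxybenzylic acetate and the benzylic isovalerate ionise.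
- A6 further needs a highly enantioselective dihydroxylation of a cis-configured cyclic alkene, a poor substrate class for that reaction, and a selective mono-acylation of the diol.
- The chosen route is longer, but its key step goes through a closed transition state with understood control, and its ring closure cannot disturb either stereocentre.

Key step: step 6

Assumption: the sense of induction of the binaphthyl phosphoric acid is taken from allyl- and crotylborations of aryl aldehydes, where the (R)-acid sends the allyl group to the Re face. The Si-face addition needed for 12 therefore calls for the (S)-acid, and the antipodal acid would be used if this reagent behaved otherwise.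

## Route

Step 1
Reactants: 1 1-(4-bromo-3-methylphenyl)ethanone
Product: 2 2-(4-bromo-3-methylphenyl)-2-methyl-1,3-dioxolane
Conditions: HOCH2CH2OH (3 equiv), p-TsOH·H2O (2 mol%), toluene, reflux, Dean–Stark
Reagents that add atoms: ethane-1,2-diol, OCCO
Why: Acid-catalysed ketalisation driven by azeotropic removal of water; the dioxolane keeps the ketone out of enolisation and out of the carbonyl addition of step 6.

Step 2
Reactants: 2 2-(4-bromo-3-methylphenyl)-2-methyl-1,3-dioxolane
Product: 3 2-[4-bromo-3-(bromomethyl)phenyl]-2-methyl-1,3-dioxolane
Conditions: NBS (1.05 equiv), 2,2'-azobis(2-methylpropionitrile) (5 mol%), K2CO3 (solid, 0.2 equiv), PhCF3, 85 °C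
Reagents that add atoms: N-bromosuccinimide, O=C1CCC(=O)N1Br
Why: Wohl–Ziegler bromination at the only benzylic C–H position; the ketal carbon has no hydrogen, and the solid base takes up HBr that could open the dioxolane. One equivalent of reagent and the ortho bromine should hold the reaction at the monobromide.

Step 3
Reactants: 3 2-[4-bromo-3-(bromomethyl)phenyl]-2-methyl-1,3-dioxolane
Product: 4 2-bromo-5-(2-methyl-1,3-dioxolan-2-yl)benzaldehyde
Conditions: NMO (4 equiv), 4 Å MS, MeCN, rt
Reagents that add atoms: 4-methylmorpholine N-oxide, C[N+]1([O-])CCOCC1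
Why: Kornblum-type oxidation of a benzylic halide with an amine N-oxide: SN2 displacement by the N-oxide oxygen, then loss of the amine from the alkoxyammonium salt gives the aldehyde under non-acidic conditions that the ketal tolerates.

Step 4
Reactants: 5 2-methylprop-2-en-1-ol
Product: 6 3-(methoxymethoxy)-2-methylprop-1-ene
Conditions: MeOCH2Cl (1.2 equiv), iPr2NEt (1.5 equiv), CH2Cl2, 0 °C to rt
Reagents that add atoms: chloromethyl methyl ether, COCCl
Why: O-alkylation of the primary alcohol with the chloromethyl ether under amine base; the acetal oxygen installed here chelates lithium in step 5.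

Step 5
Reactants: 6 3-(methoxymethoxy)-2-methylprop-1-ene; 7 2-isopropoxy-4,4,5,5-tetramethyl-1,3,2-dioxaborolane
Product: 10 2-[(2Z)-3-(methoxymethoxy)-2-methylprop-2-en-1-yl]-4,4,5,5-tetramethyl-1,3,2-dioxaborolane, via lithiated allyl ether 8 (not isolated), via lithium borate complex 9 (not isolated)
Conditions: s-BuLi (1.1 equiv), THF, −78 °C; then 7 (1.2 equiv), −78 °C to rt; pH 7 buffer
Reagents that add atoms: none
Why: Directed α-lithiation of an allylic ether: the O–CH2 protons are allylic and oxygen-activated, and lithium held by both acetal oxygens gives the chelated (Z)-oxyallyl anion, which the β-methyl group favours further by 1,2-strain in the (E) form. The borate is taken up at the γ-carbon, remote from the chelated oxygen, and loss of isopropoxide from the ate complex gives the (Z)-γ-alkoxyallyl boronate, as in known γ-alkoxyallylboronate preparations.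

Step 6
Reactants: 4 2-bromo-5-(2-methyl-1,3-dioxolan-2-yl)benzaldehyde; 10 2-[(2Z)-3-(methoxymethoxy)-2-methylprop-2-en-1-yl]-4,4,5,5-tetramethyl-1,3,2-dioxaborolane
Product: 12 (1R,2R)-1-[2-bromo-5-(2-methyl-1,3-dioxolan-2-yl)phenyl]-2-(methoxymethoxy)-3-methylbut-3-en-1-ol, via pinacol borate ester 11 (not isolated)
Conditions: (S)-3,3'-bis(2,4,6-triisopropylphenyl)-1,1'-binaphthyl-2,2'-diyl hydrogen phosphate (5 mol%), 4 Å MS, toluene, −30 °C; aq. NaHCO3
Reagents that add atoms: none
Why: The boronate adds through a closed six-membered chair (Zimmerman–Traxler) transition state with boron on the carbonyl oxygen; the C–C bond forms between the aldehyde carbon and the γ-carbon of 10, and the allyl transposition turns the methyl-bearing carbon into the 2-propenyl branch. The closest known reaction type is the chiral-phosphoric-acid-catalysed allyl- and crotylboration of aryl aldehydes with pinacol boronates, combined with the syn-selective addition of (Z)-γ-alkoxyallylboronates. The acid donates a hydrogen bond from P–OH to a pinacol oxygen while its phosphoryl oxygen contacts the formyl hydrogen, so the aldehyde sits in a pocket walled by the two triisopropylphenyl groups. No ring is closed in this step. The C1/C2 syn relationship is set by the (Z) geometry of 10, which places the γ-oxygen axial and the aryl group equatorial in the chair. The absolute configuration at C1 is set by the (S)-acid, chosen to open the Si face of the aldehyde, and C2 follows from the chair. The step needs selectivity for the aldehyde, secured by the ketal on the second carbonyl, γ-regioselectivity, which is inherent in the cyclic transition state, and a slow uncatalysed background, which the β-methyl group and the low temperature favour. The ortho bromine is a spectator here and is the handle for step 8.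

Step 7
Reactants: 12 (1R,2R)-1-[2-bromo-5-(2-methyl-1,3-dioxolan-2-yl)phenyl]-2-(methoxymethoxy)-3-methylbut-3-en-1-ol
Product: 13 1-{4-bromo-3-[(1R,2R)-1,2-dihydroxy-3-methylbut-3-en-1-yl]phenyl}ethanone
Conditions: aq. HCl (2 M), MeOH–THF, 40 °C
Reagents that add atoms: water, O
Why: Acid-catalysed acetal cleavage removes the dioxolane and the methoxymethyl ether together, with methanol carrying the formaldehyde unit away as its dimethyl acetal. The electron-poor aryl ring (bromine, acetyl) makes the benzylic C–O bond slow to ionise, so both stereocentres should be retained.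

Step 8
Reactants: 13 1-{4-bromo-3-[(1R,2R)-1,2-dihydroxy-3-methylbut-3-en-1-yl]phenyl}ethanone
Product: 14 1-[(2R,3R)-3-hydroxy-2-(prop-1-en-2-yl)-2,3-dihydro-1-benzofuran-5-yl]ethanone
Conditions: CuI (10 mol%), 3,4,7,8-tetramethyl-1,10-phenanthroline (20 mol%), Cs2CO3 (2 equiv), toluene, 100 °C, Ar
Reagents that add atoms: none
Why: Ullmann-type intramolecular C–O coupling of a secondary alcohol with an aryl bromide; only the C2 oxygen can reach the C–Br carbon through a five-membered ring, since the C3 oxygen would have to close a four-membered one, and the para acetyl group activates the C–Br bond. Neither stereocentre takes part, so the syn diol becomes the cis ring.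

Step 9
Reactants: 14 1-[(2R,3R)-3-hydroxy-2-(prop-1-en-2-yl)-2,3-dihydro-1-benzofuran-5-yl]ethanone; 15 3-methylbutanoic acid
Product: 16 (2R,3R)-5-acetyl-2-(prop-1-en-2-yl)-2,3-dihydro-1-benzofuran-3-yl 3-methylbutanoate
Conditions: DCC (1.3 equiv), 4-(dimethylamino)pyridine (10 mol%), CH2Cl2, 0 °C to rt
Reagents that add atoms: none
Why: Steglich esterification of the only free hydroxyl; the neutral carbodiimide conditions should not provoke loss of the C3 oxygen toward the benzofuran, and the C–O bond at C3 is not broken, so the configuration is retained.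

Step 10
Reactants: 16 (2R,3R)-5-acetyl-2-(prop-1-en-2-yl)-2,3-dihydro-1-benzofuran-3-yl 3-methylbutanoate
Product: 17 (2R,3R)-5-[(1S)-1-hydroxyethyl]-2-(prop-1-en-2-yl)-2,3-dihydro-1-benzofuran-3-yl 3-methylbutanoate
Conditions: RuCl(p-cymene)[(S,S)-TsNCHPhCHPhNH2] (1 mol%), HCO2H–Et3N (5:2), EtOAc, 30 °C
Reagents that add atoms: none
Why: Noyori asymmetric transfer hydrogenation of an aryl methyl ketone; the (S,S)-diamine complex transfers Ru–H and N–H through an outer-sphere six-membered transition state to give the (S)-carbinol, the catalyst alone setting C1' because the ring stereocentres are remote. The ester and the unactivated alkene are not reduced under these conditions.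

Step 11
Reactants: 17 (2R,3R)-5-[(1S)-1-hydroxyethyl]-2-(prop-1-en-2-yl)-2,3-dihydro-1-benzofuran-3-yl 3-methylbutanoate
Product: 18 (2R,3R)-5-[(1S)-1-acetoxyethyl]-2-(prop-1-en-2-yl)-2,3-dihydro-1-benzofuran-3-yl 3-methylbutanoate
Conditions: Ac2O (1.5 equiv), Et3N (2 equiv), 4-(dimethylamino)pyridine (5 mol%), CH2Cl2, 0 °C
Reagents that add atoms: acetic anhydride, CC(=O)OC(C)=O
Why: Nucleophile-catalysed acylation of the only free hydroxyl under basic conditions; the C1'–O bond is not broken, so the (S) configuration is kept.

Step 12
Reactants: 18 (2R,3R)-5-[(1S)-1-acetoxyethyl]-2-(prop-1-en-2-yl)-2,3-dihydro-1-benzofuran-3-yl 3-methylbutanoate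
Product: 19 (2R,3R)-5-[(1S)-1-acetoxyethyl]-2-(3-hydroxyprop-1-en-2-yl)-2,3-dihydro-1-benzofuran-3-yl 3-methylbutanoate
Conditions: SeO2 (0.3 equiv), t-BuOOH (3 equiv, anhydrous), CH2Cl2, rt
Reagents that add atoms: selenium dioxide, O=[Se]=O; tert-butyl hydroperoxide, CC(C)(C)OO
Why: Selenium dioxide allylic oxidation (ene reaction, then [2,3]-sigmatropic shift) with the hydroperoxide as reoxidant; on this 1,1-disubstituted alkene the ene step should take a methyl hydrogen in preference to the C2–H, which is deactivated by its oxygen and shielded by ring B, so the double bond returns to its place and the primary allylic alcohol results. No methyl ketone is left at this stage that could undergo Riley oxidation.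

Step 13
Reactants: 19 (2R,3R)-5-[(1S)-1-acetoxyethyl]-2-(3-hydroxyprop-1-en-2-yl)-2,3-dihydro-1-benzofuran-3-yl 3-methylbutanoate
Product: 20 (2R,3R)-5-[(1S)-1-acetoxyethyl]-2-(3-oxoprop-1-en-2-yl)-2,3-dihydro-1-benzofuran-3-yl 3-methylbutanoate
Conditions: MnO2 (activated, 15 equiv), CH2Cl2, rt
Reagents that add atoms: none
Why: Heterogeneous MnO2 oxidation is selective for allylic alcohols and neutral, so both esters and all three stereocentres are left alone; the sensitive propenal is made in the last step.

## Compound list

1 | 1-(4-bromo-3-methylphenyl)ethanone | CC(=O)c1ccc(Br)c(C)c1 | starting material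
2 | 2-(4-bromo-3-methylphenyl)-2-methyl-1,3-dioxolane | Cc1cc(C2(C)OCCO2)ccc1Br | intermediate
3 | 2-[4-bromo-3-(bromomethyl)phenyl]-2-methyl-1,3-dioxolane | BrCc1cc(C2(C)OCCO2)ccc1Br | intermediate
4 | 2-bromo-5-(2-methyl-1,3-dioxolan-2-yl)benzaldehyde | O=Cc1cc(C2(C)OCCO2)ccc1Br | intermediate
5 | 2-methylprop-2-en-1-ol | C=C(C)CO | starting material
6 | 3-(methoxymethoxy)-2-methylprop-1-ene | C=C(C)COCOC | intermediate
7 | 2-isopropoxy-4,4,5,5-tetramethyl-1,3,2-dioxaborolane | CC(C)OB1OC(C)(C)C(C)(C)O1 | starting material
8 | [(2Z)-3-(methoxymethoxy)-2-methylprop-2-en-1-yl]lithium (chelated oxyallyl anion, not isolated) | [Li]C/C(C)=C\OCOC | intermediate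
9 | lithium [(2Z)-3-(methoxymethoxy)-2-methylprop-2-en-1-yl](propan-2-yloxy)(2,3-dimethylbutane-2,3-diolato)borate (not isolated) | [Li+].COCO/C=C(/C)C[B-]1(OC(C)C)OC(C)(C)C(C)(C)O1 | intermediate
10 | 2-[(2Z)-3-(methoxymethoxy)-2-methylprop-2-en-1-yl]-4,4,5,5-tetramethyl-1,3,2-dioxaborolane | COCO/C=C(/C)CB1OC(C)(C)C(C)(C)O1 | intermediate
11 | 2-{(1R,2R)-1-[2-bromo-5-(2-methyl-1,3-dioxolan-2-yl)phenyl]-2-(methoxymethoxy)-3-methylbut-3-en-1-yloxy}-4,4,5,5-tetramethyl-1,3,2-dioxaborolane (not isolated) | C=C(C)[C@@H](OCOC)[C@H](OB1OC(C)(C)C(C)(C)O1)c1cc(C2(C)OCCO2)ccc1Br | intermediate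
12 | (1R,2R)-1-[2-bromo-5-(2-methyl-1,3-dioxolan-2-yl)phenyl]-2-(methoxymethoxy)-3-methylbut-3-en-1-ol | C=C(C)[C@@H](OCOC)[C@H](O)c1cc(C2(C)OCCO2)ccc1Br | intermediate
13 | 1-{4-bromo-3-[(1R,2R)-1,2-dihydroxy-3-methylbut-3-en-1-yl]phenyl}ethanone | C=C(C)[C@@H](O)[C@H](O)c1cc(C(C)=O)ccc1Br | intermediate
14 | 1-[(2R,3R)-3-hydroxy-2-(prop-1-en-2-yl)-2,3-dihydro-1-benzofuran-5-yl]ethanone | C=C(C)[C@H]1Oc2ccc(C(C)=O)cc2[C@H]1O | intermediate
15 | 3-methylbutanoic acid | CC(C)CC(O)=O | starting material
16 | (2R,3R)-5-acetyl-2-(prop-1-en-2-yl)-2,3-dihydro-1-benzofuran-3-yl 3-methylbutanoate | C=C(C)[C@H]1Oc2ccc(C(C)=O)cc2[C@H]1OC(=O)CC(C)C | intermediate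
17 | (2R,3R)-5-[(1S)-1-hydroxyethyl]-2-(prop-1-en-2-yl)-2,3-dihydro-1-benzofuran-3-yl 3-methylbutanoate | C=C(C)[C@H]1Oc2ccc([C@H](C)O)cc2[C@H]1OC(=O)CC(C)C | intermediate
18 | (2R,3R)-5-[(1S)-1-acetoxyethyl]-2-(prop-1-en-2-yl)-2,3-dihydro-1-benzofuran-3-yl 3-methylbutanoate | C=C(C)[C@H]1Oc2ccc([C@H](C)OC(C)=O)cc2[C@H]1OC(=O)CC(C)C | intermediate
19 | (2R,3R)-5-[(1S)-1-acetoxyethyl]-2-(3-hydroxyprop-1-en-2-yl)-2,3-dihydro-1-benzofuran-3-yl 3-methylbutanoate | C=C(CO)[C@H]1Oc2ccc([C@H](C)OC(C)=O)cc2[C@H]1OC(=O)CC(C)C | intermediate
20 | (2R,3R)-5-[(1S)-1-acetoxyethyl]-2-(3-oxoprop-1-en-2-yl)-2,3-dihydro-1-benzofuran-3-yl 3-methylbutanoate | C=C(C=O)[C@H]1Oc2ccc([C@H](C)OC(C)=O)cc2[C@H]1OC(=O)CC(C)C | target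

## Step count and least certain steps

Total: 13 steps. Longest linear sequence: 11 steps (1 → 2 → 3 → 4, then steps 6 to 13); the boronate branch (steps 4 and 5) joins at step 6.

**Step 6 (key step).** The most likely failure is poor facial selectivity, possibly with a slow catalysed reaction. The ortho bromine crowds the carbonyl, the acetal oxygens of 4 and 10 can compete for the hydrogen bond of the acid, and the β-methyl group slows the catalysed path, so the uncatalysed racemic addition gains weight. The syn relationship is less at risk, because it comes from the chair.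

The fallback replaces catalyst control by stoichiometric reagent control (Brown-type alkoxyallylboration). It sets out from ether 6 and aldehyde 4. Anion 8 is generated as in step 5 and trapped with (−)-B-methoxydiisopinocampheylborane, and BF3·OEt2 then releases [(2Z)-3-(methoxymethoxy)-2-methylprop-2-en-1-yl]bis[(1R,2S,3R,5R)-2,6,6-trimethylbicyclo[3.1.1]hept-3-yl]borane F1 in the flask. This enantiomer of the borane is the one expected to attack the Si face. Aldehyde 4 is added at −78 °C, and oxidative work-up (NaOH, H2O2) should give 12, where the fallback returns to the route. It also removes the need to isolate 10.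

**Step 5.** The most likely failure is metalation that is not confined to the O–CH2 group (loss of a methyl proton, or incomplete metalation), together with some boron uptake at the oxygen-bearing carbon. Both would give isomeric boronates that are hard to separate from 10, which is itself a hydrolytically delicate enol ether.

The fallback generates the same anion by tin–lithium exchange, which fixes the site of metalation. It sets out from alcohol 5, which is oxidised with MnO2 to 2-methylprop-2-enal F2. Bu3SnLi adds 1,2 at −78 °C to give 2-methyl-1-(tributylstannyl)prop-2-en-1-ol F3. This is protected at once with MeOCH2Cl and iPr2NEt as tributyl[1-(methoxymethoxy)-2-methylprop-2-en-1-yl]stannane F4. n-BuLi in THF at −78 °C then gives 8, where the fallback returns to the route, and borate 7 is added as before.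

**Step 7.** The most likely failure is transfer of the formaldehyde unit of the cleaved ether to the neighbouring hydroxyl, closing a cyclic methylene acetal over the diol. Acid-induced addition of solvent to the 2-propenyl group is a second risk.

The fallback changes the oxygen protecting group to one that releases no formaldehyde and falls under much milder acid. It sets out from alcohol 5, which with dihydropyran and pyridinium p-toluenesulfonate gives 2-[(2-methylprop-2-en-1-yl)oxy]oxane F5. Lithiation and borylation with 7 as in step 5 give 4,4,5,5-tetramethyl-2-[(2Z)-2-methyl-3-(oxan-2-yloxy)prop-2-en-1-yl]-1,3,2-dioxaborolane F6. The key step with 4 then gives (1R,2R)-1-[2-bromo-5-(2-methyl-1,3-dioxolan-2-yl)phenyl]-3-methyl-2-(oxan-2-yloxy)but-3-en-1-ol F7. Dilute aqueous HCl in THF at room temperature removes both acetals and returns to the route at 13.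

**Step 8.** The most likely failure is a sluggish C–O coupling, so that base-driven self-condensation of the methyl ketone or hydrodebromination of the aryl bromide takes over at the temperature needed.

The fallback closes the ring by nucleophilic aromatic substitution on a fluoride para to the acetyl group, without a metal. It sets out from boronate 10 and uses commercial 1-(4-fluoro-3-methylphenyl)ethanone F8. This is carried through the chemistry of steps 1 to 3: ketalisation to 2-(4-fluoro-3-methylphenyl)-2-methyl-1,3-dioxolane F9, radical bromination to 2-[3-(bromomethyl)-4-fluorophenyl]-2-methyl-1,3-dioxolane F10, and N-oxide oxidation to 2-fluoro-5-(2-methyl-1,3-dioxolan-2-yl)benzaldehyde F11. The key step with 10 gives (1R,2R)-1-[2-fluoro-5-(2-methyl-1,3-dioxolan-2-yl)phenyl]-2-(methoxymethoxy)-3-methylbut-3-en-1-ol F12, and acid as in step 7 gives 1-{3-[(1R,2R)-1,2-dihydroxy-3-methylbut-3-en-1-yl]-4-fluorophenyl}ethanone F13. K2CO3 in DMF at 60 °C should then close ring B through the C2 alkoxide and return to the route at 14.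

**Step 12.** The most likely failure is ionisation of the p-alkoxybenzylic acetate, or loss of the C3 ester toward the benzofuran, under the acidic selenium species. Attack at the C2–H and over-oxidation are lesser risks.

The fallback replaces the selenium oxidation by an ene-type allylic chlorination followed by a Kornblum-type oxidation. It sets out from 18. Ca(OCl)2 with solid CO2 in CH2Cl2–H2O at 0 °C should give (2R,3R)-5-[(1S)-1-acetoxyethyl]-2-(3-chloroprop-1-en-2-yl)-2,3-dihydro-1-benzofuran-3-yl 3-methylbutanoate F14. NMO with catalytic NaI in MeCN then converts the allylic chloride into the aldehyde and returns to the route at 20, without passing through 19.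

## Further compounds

F1 | step 6 | [(2Z)-3-(methoxymethoxy)-2-methylprop-2-en-1-yl]bis[(1R,2S,3R,5R)-2,6,6-trimethylbicyclo[3.1.1]hept-3-yl]borane | COCO/C=C(/C)CB([C@@H]1C[C@@H]2C[C@H]([C@H]1C)C2(C)C)[C@@H]1C[C@@H]2C[C@H]([C@H]1C)C2(C)C
F2 | step 5 | 2-methylprop-2-enal | C=C(C)C=O
F3 | step 5 | 2-methyl-1-(tributylstannyl)prop-2-en-1-ol (racemic) | C=C(C)C(O)[Sn](CCCC)(CCCC)CCCC
F4 | step 5 | tributyl[1-(methoxymethoxy)-2-methylprop-2-en-1-yl]stannane (racemic) | C=C(C)C(OCOC)[Sn](CCCC)(CCCC)CCCC
F5 | step 7 | 2-[(2-methylprop-2-en-1-yl)oxy]oxane (racemic) | C=C(C)COC1CCCCO1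
F6 | step 7 | 4,4,5,5-tetramethyl-2-[(2Z)-2-methyl-3-(oxan-2-yloxy)prop-2-en-1-yl]-1,3,2-dioxaborolane | C1CCOC(C1)O/C=C(/C)CB1OC(C)(C)C(C)(C)O1
F7 | step 7 | (1R,2R)-1-[2-bromo-5-(2-methyl-1,3-dioxolan-2-yl)phenyl]-3-methyl-2-(oxan-2-yloxy)but-3-en-1-ol (both epimers at the oxane carbon) | C=C(C)[C@@H](OC1CCCCO1)[C@H](O)c1cc(C2(C)OCCO2)ccc1Br
F8 | step 8 | 1-(4-fluoro-3-methylphenyl)ethanone | CC(=O)c1ccc(F)c(C)c1
F9 | step 8 | 2-(4-fluoro-3-methylphenyl)-2-methyl-1,3-dioxolane | Cc1cc(C2(C)OCCO2)ccc1F
F10 | step 8 | 2-[3-(bromomethyl)-4-fluorophenyl]-2-methyl-1,3-dioxolane | BrCc1cc(C2(C)OCCO2)ccc1F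
F11 | step 8 | 2-fluoro-5-(2-methyl-1,3-dioxolan-2-yl)benzaldehyde | O=Cc1cc(C2(C)OCCO2)ccc1F
F12 | step 8 | (1R,2R)-1-[2-fluoro-5-(2-methyl-1,3-dioxolan-2-yl)phenyl]-2-(methoxymethoxy)-3-methylbut-3-en-1-ol | C=C(C)[C@@H](OCOC)[C@H](O)c1cc(C2(C)OCCO2)ccc1F
F13 | step 8 | 1-{3-[(1R,2R)-1,2-dihydroxy-3-methylbut-3-en-1-yl]-4-fluorophenyl}ethanone | C=C(C)[C@@H](O)[C@H](O)c1cc(C(C)=O)ccc1F
F14 | step 12 | (2R,3R)-5-[(1S)-1-acetoxyethyl]-2-(3-chloroprop-1-en-2-yl)-2,3-dihydro-1-benzofuran-3-yl 3-methylbutanoate | C=C(CCl)[C@H]1Oc2ccc([C@H](C)OC(C)=O)cc2[C@H]1OC(=O)CC(C)C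
A1 | alternative 1 | methyl (2R,3R)-3-(tert-butyldimethylsilyloxy)-2-(prop-1-en-2-yl)-2,3-dihydro-1-benzofuran-5-carboxylate | C=C(C)[C@H]1Oc2ccc(C(=O)OC)cc2[C@H]1O[Si](C)(C)C(C)(C)C
A2 | alternative 1 | methyl 3-{[(3R,4R)-4-(tert-butyldimethylsilyloxy)-2-methylhex-1-en-5-yn-3-yl]oxy}-2-oxo-2H-pyran-6-carboxylate | C=C(C)[C@@H](OC1=CC=C(C(=O)OC)OC1=O)[C@H](O[Si](C)(C)C(C)(C)C)C#C
A3 | alternative 2 | (2R,3R)-2-(2,2-dimethyl-1,3-dioxan-5-yl)-5-[(1S)-1-hydroxyethyl]-2,3-dihydro-1-benzofuran-3-ol | CC1(C)OCC(CO1)[C@H]1Oc2ccc([C@H](C)O)cc2[C@H]1O
A4 | alternative 2 | 5-acetyl-2-(2,2-dimethyl-1,3-dioxan-5-yl)-1-benzofuran-3(2H)-one (racemic) | CC(=O)c1ccc2OC(C3COC(C)(C)OC3)C(=O)c2c1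
A5 | alternative 3 | (2R,3R)-5-[(1S)-1-acetoxyethyl]-2-(prop-1-en-2-yl)-2,3-dihydro-1-benzofuran-3-yl 3-methylbutanoate | C=C(C)[C@H]1Oc2ccc([C@H](C)OC(C)=O)cc2[C@H]1OC(=O)CC(C)C
A6 | alternative 3 | (3R,4R)-6-[(1S)-1-acetoxyethyl]-3-hydroxy-2,2-dimethyl-3,4-dihydro-2H-chromen-4-yl 3-methylbutanoate | CC(=O)O[C@@H](C)c1ccc2OC(C)(C)[C@H](O)[C@H](OC(=O)CC(C)C)c2c1
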